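**Plan**

1. Retrosynthetic cuts, in order: (a) the chain bond C2'–C3' (chain carbons counted from the ring), giving a tridecyl radical, which is tetradecanoic (myristic) acid minus CO2, and 2-ethenyl-5,7-dihydroxy-6,8-dimethylchromone; (b) the vinyl group back to a 2-(2-methylsulfanylethyl) group; (c) the pyranone ring at O1–C2 and C2–C3, back to an o-hydroxyacetophenone and a C4 acid chloride; (d) the two aryl C–CH3 bonds, back to phloroacetophenone and MeI.
2. Enabling feature: in the 4-pyranone ring the unit O1–C2=C3–C4=O makes a vinyl group on C2 the end of a dienone (C2'=C1'–C2=C3–C4=O). Its terminal carbon C2' is the δ-position and accepts a nucleophilic alkyl radical; the adduct radical at C1' is delocalised over C2, C3 and the C4 carbonyl oxygen.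
3. Forward order: the benzene ring is bought; the ring methyls go on first; C-acylation and closure of the pyranone ring follow; the vinyl acceptor is unveiled; the C13 chain is joined last, on the unprotected chromone, so the union gives the target directly and the route carries no protecting group.
4. Stereochemistry: the target has no stereocentre and no stereogenic double bond, so nothing has to be controlled.

Key step: step 5

Remark: the three starting materials are taken as catalogue chemicals; the thioether is a temporary helper that leaves again in step 3.

**Step 1**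
Reactants: 1 1-(2,4,6-trihydroxyphenyl)ethan-1-one (2',4',6'-trihydroxyacetophenone)
Product: 2 1-(2,4,6-trihydroxy-3,5-dimethylphenyl)ethan-1-one
Conditions: MeI (2.2 equiv), NaOMe (3 equiv), MeOH, 0 °C to rt; aq. HCl
Reagents that add atoms: iodomethane, CI
Why: Nuclear C-methylation of a phloroglucinol, in which the polyphenoxide of 1 reacts as a vinylogous enolate at the two free ring carbons C3' and C5', should give the aromatic 3',5'-dimethyl compound as main product when MeI is limited to about two equivalents and the temperature is kept low to hold back geminal dimethylation.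

**Step 2**
Reactants: 2 1-(2,4,6-trihydroxy-3,5-dimethylphenyl)ethan-1-one; 3 3-(methylsulfanyl)propanoyl chloride
Product: 5 5,7-dihydroxy-6,8-dimethyl-2-[2-(methylsulfanyl)ethyl]-4H-chromen-4-one, via aryl 1,3-diketone 4 (not isolated)
Conditions: LiHMDS (5 equiv), THF, −78 °C, then 3, −78 °C to rt; aq. HCl; then AcOH, H2SO4 (cat.), 100 °C
Reagents that add atoms: none
Why: Claisen-type C-acylation of the polylithiated o-hydroxyacetophenone (three phenoxides plus the ketone enolate, the fifth equivalent of base taking up the acidic diketone 4, and any O-acylated material converging by Baker–Venkataraman acyl transfer) followed by acid-catalysed cyclodehydration should close the pyranone ring by attack of an ortho hydroxyl on the distal carbonyl; the two ortho hydroxyls are equivalent, so only one chromone can form, and the thioether is inert throughout.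

**Step 3**
Reactants: 5 5,7-dihydroxy-6,8-dimethyl-2-[2-(methylsulfanyl)ethyl]-4H-chromen-4-one
Product: 7 2-ethenyl-5,7-dihydroxy-6,8-dimethyl-4H-chromen-4-one, via sulfonium triflate 6 (not isolated)
Conditions: MeOTf (1.05 equiv), CH2Cl2, 0 °C; then K2CO3, MeCN, BHT (cat.), rt; dilute HCl work-up
Reagents that add atoms: none
Why: The dialkyl sulfide is far more nucleophilic than the un-ionised phenols or the hydrogen-bonded pyranone carbonyl, so S-methylation should be selective and place a neutral leaving group β to C1', whose hydrogens are vinylogously acidic through C2=C3–C4=O, so that carbonate effects an E1cB-type sulfonium elimination of dimethyl sulfide (which carries off the methyl brought in by MeOTf) to give the 2-vinylchromone.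

**Step 4**
Reactants: 8 tetradecanoic acid (myristic acid)
Product: 9 1,3-dioxoisoindolin-2-yl tetradecanoate
Conditions: N-hydroxyphthalimide (1.1 equiv), DIC (1.1 equiv), DMAP (5 mol%), CH2Cl2, rt
Reagents that add atoms: N-hydroxyphthalimide, O=C1c2ccccc2C(=O)N1O
Why: Carbodiimide-mediated (Steglich-type) esterification should give the stable redox-active ester, which releases the primary tridecyl radical and CO2 on single-electron reduction.

**Step 5**
Reactants: 7 2-ethenyl-5,7-dihydroxy-6,8-dimethyl-4H-chromen-4-one; 9 1,3-dioxoisoindolin-2-yl tetradecanoate
Product: 10 5,7-dihydroxy-6,8-dimethyl-2-pentadecyl-4H-chromen-4-one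
Conditions: 9 (1.5 equiv), Ru(bpy)3Cl2·6H2O (2 mol%), Hantzsch ester (2 equiv), degassed DMF, blue LEDs (450 nm), rt
Reagents that add atoms: none
Why: Under blue light excited Ru(bpy)3(2+) is reductively quenched by the Hantzsch ester, the resulting Ru(I) transfers an electron to the N-acyloxyphthalimide 9, and its radical anion fragments to phthalimide anion, CO2 and the primary tridecyl radical, which adds to the unsubstituted terminal carbon C2' of the vinyl group of 7; the adduct radical at C1', delocalised over C2=C3 and the C4 carbonyl oxygen and flanked by O1, is then quenched by hydrogen-atom transfer from the Hantzsch ester (or reduced and protonated), and any 2-alkylidene-chromanone tautomer should revert to the aromatic 4-pyranone. The closest known reaction type is the decarboxylative Giese reaction of redox-active esters with electron-poor alkenes, here in its vinylogous (1,6) mode as known for dienones and vinyl-substituted electron-poor heteroarenes. No ring is closed and no stereocentre is formed. The step needs site selectivity for C2' over C2 and C3 of the pyranone, which the free CH2 terminus and the far more stabilised adduct radical should secure, and chemoselectivity for C–C bond formation over hydrogen abstraction from the phenols, which is favoured because 5-OH is chelated to the C4 carbonyl, 7-OH is conjugated to it and no base is present to form an oxidisable phenoxide. Telomerisation should be held back by the low reactivity of the stabilised adduct radical towards a second molecule of 7 and by the excess of hydrogen donor, and loss of some tridecyl radical to tridecane is covered by the excess of 9.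

**Compound list**

1 | 1-(2,4,6-trihydroxyphenyl)ethan-1-one | CC(=O)c1c(O)cc(O)cc1O | starting material
2 | 1-(2,4,6-trihydroxy-3,5-dimethylphenyl)ethan-1-one | CC(=O)c1c(O)c(C)c(O)c(C)c1O | intermediate
3 | 3-(methylsulfanyl)propanoyl chloride | CSCCC(=O)Cl | starting material
4 | 5-(methylsulfanyl)-1-(2,4,6-trihydroxy-3,5-dimethylphenyl)pentane-1,3-dione (formed and consumed in step 2) | CSCCC(=O)CC(=O)c1c(O)c(C)c(O)c(C)c1O | intermediate
5 | 5,7-dihydroxy-6,8-dimethyl-2-[2-(methylsulfanyl)ethyl]-4H-chromen-4-one | CSCCc1cc(=O)c2c(O)c(C)c(O)c(C)c2o1 | intermediate
6 | [2-(5,7-dihydroxy-6,8-dimethyl-4-oxo-4H-chromen-2-yl)ethyl]dimethylsulfonium trifluoromethanesulfonate (formed and consumed in step 3) | C[S+](C)CCc1cc(=O)c2c(O)c(C)c(O)c(C)c2o1.[O-]S(=O)(=O)C(F)(F)F | intermediate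
7 | 2-ethenyl-5,7-dihydroxy-6,8-dimethyl-4H-chromen-4-one | C=Cc1cc(=O)c2c(O)c(C)c(O)c(C)c2o1 | intermediate
8 | tetradecanoic acid | CCCCCCCCCCCCCC(=O)O | starting material
9 | 1,3-dioxoisoindolin-2-yl tetradecanoate | CCCCCCCCCCCCCC(=O)ON1C(=O)c2ccccc2C1=O | intermediate
10 | 5,7-dihydroxy-6,8-dimethyl-2-pentadecyl-4H-chromen-4-one | CCCCCCCCCCCCCCCc1cc(=O)c2c(O)c(C)c(O)c(C)c2o1 | target

**Count**

Total steps: 5. Longest linear sequence: 4 (steps 1, 2, 3, 5); step 4 is a one-step side branch.

**Steps most likely to fail**

Step 5. The tridecyl radical may be reduced to tridecane before it adds, the stabilised adduct radical may telomerise with more vinylchromone, or hydrogen abstraction from the phenols may stall the chain. The fallback joins the same bond by polar means on a protected substrate. It sets out from 7, which is silylated with TBSOTf and 2,6-lutidine in CH2Cl2 to 5,7-bis(tert-butyldimethylsilyloxy)-2-ethenyl-6,8-dimethyl-4H-chromen-4-one F1. Tridecylmagnesium bromide F2, made from commercial 1-bromotridecane and magnesium in THF, is then added to F1 with CuBr·SMe2 (10 mol%) at −40 °C; this copper-catalysed 1,6-conjugate addition should give, after aqueous NH4Cl, 5,7-bis(tert-butyldimethylsilyloxy)-6,8-dimethyl-2-pentadecyl-4H-chromen-4-one F3. TBAF in THF removes both silyl groups and the fallback returns to the route at 10.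

Step 2. The acid chloride may acylate phenoxide oxygen without onward acyl transfer, may be lost as a ketene by enolisation, or the polylithiated ketone may precipitate and react incompletely. The fallback masks two phenols and uses a classical ester Claisen condensation. It sets out from 2, which with MOMCl (2.2 equiv) and iPr2NEt in CH2Cl2 gives 1-[2-hydroxy-4,6-bis(methoxymethoxy)-3,5-dimethylphenyl]ethan-1-one F4. Condensation of F4 with commercial methyl 3-(methylsulfanyl)propanoate (NaH, THF, reflux) should give 1-[2-hydroxy-4,6-bis(methoxymethoxy)-3,5-dimethylphenyl]-5-(methylsulfanyl)pentane-1,3-dione F5. HCl in MeOH at reflux then closes the pyranone ring and cleaves both MOM ethers, and the fallback returns at 5.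

Step 3. Methylation may spill over to the 7-hydroxyl or the pyranone carbonyl, the sulfonium salt may transfer a methyl group to the phenoxide faster than it eliminates, or the vinyl product may oligomerise under base. The fallback replaces the ionic elimination by a neutral thermal one. It sets out from 5, which with 30% H2O2 (1.1 equiv) in hexafluoroisopropanol at rt should give 5,7-dihydroxy-2-[2-(methylsulfinyl)ethyl]-6,8-dimethyl-4H-chromen-4-one F6. Heating F6 in toluene or xylene (110–140 °C, solid NaHCO3, BHT) should expel methanesulfenic acid by syn-elimination, and the fallback returns at 7.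

**Further compounds**

F1 | step 5 | 5,7-bis(tert-butyldimethylsilyloxy)-2-ethenyl-6,8-dimethyl-4H-chromen-4-one | C=Cc1cc(=O)c2c(O[Si](C)(C)C(C)(C)C)c(C)c(O[Si](C)(C)C(C)(C)C)c(C)c2o1
F2 | step 5 | tridecylmagnesium bromide | CCCCCCCCCCCCC[Mg]Br
F3 | step 5 | 5,7-bis(tert-butyldimethylsilyloxy)-6,8-dimethyl-2-pentadecyl-4H-chromen-4-one | CCCCCCCCCCCCCCCc1cc(=O)c2c(O[Si](C)(C)C(C)(C)C)c(C)c(O[Si](C)(C)C(C)(C)C)c(C)c2o1
F4 | step 2 | 1-[2-hydroxy-4,6-bis(methoxymethoxy)-3,5-dimethylphenyl]ethan-1-one | CC(=O)c1c(O)c(C)c(OCOC)c(C)c1OCOC
F5 | step 2 | 1-[2-hydroxy-4,6-bis(methoxymethoxy)-3,5-dimethylphenyl]-5-(methylsulfanyl)pentane-1,3-dione | CSCCC(=O)CC(=O)c1c(O)c(C)c(OCOC)c(C)c1OCOC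
F6 | step 3 | 5,7-dihydroxy-2-[2-(methylsulfinyl)ethyl]-6,8-dimethyl-4H-chromen-4-one | CS(=O)CCc1cc(=O)c2c(O)c(C)c(O)c(C)c2o1
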